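**Retrosynthetic overview**
- Ring C (dihydrofuran) is closed last. The C11a–O11 bond is cut to the para-quinone methide of a cis-(3S,4S)-2'-hydroxyisoflavan-4-ol. That alcohol is not isolated but traced back to the flat 2'-hydroxyisoflavone, so one flask (transfer hydrogenation with dynamic kinetic resolution, then acid) sets C6a and C11a and closes the ring.
- The isoflavone is cut at the C3–aryl bond to a 3-iodochromone and the ring D boronic acid; the pyranone comes from an o-hydroxyacetophenone.
- The dimethyldihydropyran is cut to phloroacetophenone and isoprene (C-prenylation, then O-cyclisation). A pivalate on the para oxygen forces the ring oxygen next to the acyl carbon (later C1); it is the only protecting group and is removed in the coupling flask.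
- Order of ring formation: dihydropyran, then pyranone (later ring B), then dihydrofuran (ring C).

Assumption: (2-hydroxy-4-methoxyphenyl)boronic acid is taken as a catalogue building block.

**Step 1**
Reactants: 1 2,4,6-trihydroxyacetophenone
Product: 2 4-acetyl-3,5-dihydroxyphenyl pivalate
Conditions: PivCl (1.05 equiv), Et3N (1.1 equiv), THF, −20 → 0 °C
Reagents that add atoms: pivaloyl chloride, CC(C)(C)C(=O)Cl
Why: Chemoselective O-acylation, because the hydroxyl para to the acetyl group is the most acidic and the only one neither hydrogen-bonded to nor flanked by the carbonyl, so one equivalent of the bulky acid chloride esterifies it alone.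

**Step 2**
Reactants: 2 4-acetyl-3,5-dihydroxyphenyl pivalate; 3 isoprene
Product: 5 8-acetyl-7-hydroxy-2,2-dimethylchroman-5-yl pivalate, via C-prenyl ketone 4 (not isolated)
Conditions: isoprene (1.5 equiv), Amberlyst 15 (dry, H+ form), THF/heptane 1:1, sealed tube, 65 °C
Reagents that add atoms: none
Why: Acid-catalysed Friedel–Crafts prenylation at the one kind of free ring carbon, then Markovnikov hydroalkoxylation of the prenyl double bond by the only free neighbouring hydroxyl (the ortho one, since the para oxygen is esterified), which copies the prenyltransferase/cyclase sequence and places the ring oxygen next to the acetyl carbon.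

**Step 3**
Reactants: 5 8-acetyl-7-hydroxy-2,2-dimethylchroman-5-yl pivalate
Product: 7 9-iodo-2,2-dimethyl-10-oxo-3,4-dihydro-2H,10H-pyrano[2,3-f]chromen-5-yl pivalate (3-iodochromone), via enaminone 6 (not isolated)
Conditions: DMF-DMA (3 equiv), toluene, 85 °C; evaporate; I2 (1.5 equiv), CHCl3, rt
Reagents that add atoms: N,N-dimethylformamide dimethyl acetal, COC(OC)N(C)C; iodine, II
Why: Enaminone formation followed by iodocyclisation (α-iodination, attack of the one remaining ortho phenol on the iminium carbon, loss of dimethylamine) is the standard 3-iodochromone synthesis, and the pivalate keeps DMF-DMA from methylating the acidic para phenol.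

**Step 4**
Reactants: 7 3-iodochromone; 8 (2-hydroxy-4-methoxyphenyl)boronic acid
Product: 10 5-hydroxy-9-(2-hydroxy-4-methoxyphenyl)-2,2-dimethyl-3,4-dihydro-2H,10H-pyrano[2,3-f]chromen-10-one (2'-hydroxyisoflavone), via pivaloyl isoflavone 9 (not isolated)
Conditions: 8 (1.5 equiv), Pd(PPh3)4 (5 mol%), K2CO3 (3 equiv), degassed DME/H2O 4:1, 70 °C; then MeOH, 45 °C
Reagents that add atoms: none
Why: Suzuki–Miyaura coupling at the reactive C–I bond (the aryl pivalate C–O bond is inert to Pd(PPh3)4), then carbonate-mediated methanolysis of the activated aryl pivalate in the same flask.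

**Step 5**
Reactants: 10 2'-hydroxyisoflavone
Product: 14 (6aS,11aS)-pterocarpan (target), via racemising isoflavanone 11 (not isolated), via cis-isoflavan-4-ol 12 (not isolated), via para-quinone methide 13 (not isolated)
Conditions: RuCl(p-cymene)[(S,S)-TsDPEN] (5 mol%), HCO2H/Et3N 5:2, EtOAc, 45 °C; then conc. HCl, EtOH, 0 °C → rt, ≤1 h
Reagents that add atoms: none
Why: Noyori–Ikariya asymmetric transfer hydrogenation first reduces the chromone C=C to the easily enolised isoflavanone, whose dynamic kinetic resolution by the (S,S)-catalyst (hydride to the carbonyl face that gives 4S, the 3S epimer reacting fast) gives the cis-(3S,4S)-alcohol; acid then ionises the C4 hydroxyl with help from the para phenol (pterocarpan-synthase-type para-quinone methide) and the 2'-phenol adds to C4 on the only face that allows a cis-fused furan, so C3 becomes C6a (S) unchanged and C11a (S) follows from it.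

**Compound list**
1 | 2,4,6-trihydroxyacetophenone | CC(=O)c1c(O)cc(O)cc1O | starting material
2 | 4-acetyl-3,5-dihydroxyphenyl pivalate | CC(=O)c1c(O)cc(OC(=O)C(C)(C)C)cc1O | intermediate
3 | isoprene (2-methylbuta-1,3-diene) | C=CC(C)=C | starting material
4 | 4-acetyl-3,5-dihydroxy-2-(3-methylbut-2-en-1-yl)phenyl pivalate (not isolated) | CC(=O)c1c(O)cc(OC(=O)C(C)(C)C)c(CC=C(C)C)c1O | intermediate
5 | 8-acetyl-7-hydroxy-2,2-dimethylchroman-5-yl pivalate | CC(=O)c1c(O)cc(OC(=O)C(C)(C)C)c2CCC(C)(C)Oc12 | intermediate
6 | (E)-8-[3-(dimethylamino)prop-2-enoyl]-7-hydroxy-2,2-dimethylchroman-5-yl pivalate (not isolated) | CN(C)/C=C/C(=O)c1c(O)cc(OC(=O)C(C)(C)C)c2CCC(C)(C)Oc12 | intermediate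
7 | 9-iodo-2,2-dimethyl-10-oxo-3,4-dihydro-2H,10H-pyrano[2,3-f]chromen-5-yl pivalate; a 3-iodochromone with the pivalate on chromone C7 and the dimethyldihydropyran fused at C5 (O) and C6 (CH2) | O=C1C(I)=COc2cc(OC(=O)C(C)(C)C)c3CCC(C)(C)Oc3c12 | intermediate
8 | (2-hydroxy-4-methoxyphenyl)boronic acid | COc1ccc(B(O)O)c(O)c1 | starting material
9 | 9-(2-hydroxy-4-methoxyphenyl)-2,2-dimethyl-10-oxo-3,4-dihydro-2H,10H-pyrano[2,3-f]chromen-5-yl pivalate (not isolated) | O=C1C(c4ccc(OC)cc4O)=COc2cc(OC(=O)C(C)(C)C)c3CCC(C)(C)Oc3c12 | intermediate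
10 | 5-hydroxy-9-(2-hydroxy-4-methoxyphenyl)-2,2-dimethyl-3,4-dihydro-2H,10H-pyrano[2,3-f]chromen-10-one; the 7,2'-dihydroxy-4'-methoxyisoflavone with the dimethyldihydropyran at C5 (O) and C6 (CH2) | O=C1C(c4ccc(OC)cc4O)=COc2cc(O)c3CCC(C)(C)Oc3c12 | intermediate
11 | 2,3-dihydro derivative of 10 (isoflavanone), racemising at C3 (not isolated) | O=C1C(c4ccc(OC)cc4O)COc2cc(O)c3CCC(C)(C)Oc3c12 | intermediate
12 | cis-(3S,4S)-isoflavan-4-ol: (9S,10S)-9-(2-hydroxy-4-methoxyphenyl)-2,2-dimethyl-3,4,9,10-tetrahydro-2H,8H-pyrano[2,3-f]chromene-5,10-diol (not isolated) | O[C@H]1[C@@H](c4ccc(OC)cc4O)COc2cc(O)c3CCC(C)(C)Oc3c12 | intermediate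
13 | (3S)-para-quinone methide: 12 less water, with C7=O and a C4=C4a double bond in isoflavan numbering; reacts as such or as its O-protonated cation (not isolated) | O=C1C=C2OC[C@H](c3ccc(OC)cc3O)C=C2C2=C1CCC(C)(C)O2 | intermediate
14 | (6aS,11aS)-cis-pterocarpan with OH at C3, OMe at C9 and a 2,2-dimethyl-3,4-dihydro-2H-pyran fused at C1 (ring O) and C2 (CH2) | COc1ccc2c(c1)O[C@@H]1c3c(cc(O)c4c3OC(C)(C)CC4)OC[C@H]21 | target

**Total step count:** 5
**Longest linear sequence:** 5 (1 → 2 → 5 → 7 → 10 → 14)

**Steps most likely to fail**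

Most at risk is step 5. The chromone of 10 is electron-rich and carries free phenols, so the conjugate reduction may stall. The cation that closes ring C can also be reduced on to the isoflavan, or lose H-3 to give the isoflav-3-ene (loss of ee) if the acid stage runs too long. Fallback: set out from 10 and take the cascade apart. Pd/C with HCO2NH4 in MeOH at 60 °C reduces only the C2=C3 bond and gives the racemic isoflavanone 11, which is now isolated. Its ketone alone is then reduced under dynamic kinetic resolution (RuCl(p-cymene)[(S,S)-TsDPEN], HCO2H/Et3N, EtOAc, 40 °C) to 12, where the route is rejoined (brief acid closure to 14).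

Second is step 2. The ring of 2 is deactivated by the acetyl and pivaloyloxy groups, so slow Friedel–Crafts attack, isoprene oligomers or a second annulation on the other side can cut the yield. Fallback: set out from 2 and build the same ring by a sigmatropic route. One ortho hydroxyl is O-alkylated with 3-chloro-3-methylbut-1-yne F1 (CuCl2 cat., DBU, MeCN, 0 °C) to the aryl 1,1-dimethylpropargyl ether F2. Thermal aromatic Claisen rearrangement, 1,5-H shift and 6π-electrocyclisation (xylene, 140 °C) give the 2,2-dimethyl-2H-chromene F3; the only free ortho carbon is the right one, so the regiochemistry is unchanged. H2, Pd/C, EtOAc then saturates the chromene double bond, which comes back to the route at 5.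

Third is step 4. ortho-Hydroxyarylboronic acids protodeboronate in aqueous base, and 3-iodochromones can open at C2 with hydroxide. Fallback: set out from 7 and couple with [2-(benzyloxy)-4-methoxyphenyl]boronic acid F4 (Pd(PPh3)4, K2CO3, DME/H2O, 70 °C) to the pivaloyl benzyl ether isoflavone F5. The pivalate is methanolysed in the same flask to the 2'-benzyloxy-7-hydroxyisoflavone F6. Pd/C, H2 (1 atm), EtOAc/MeOH then cleaves the benzyl ether and reduces the C2=C3 bond, giving the racemic isoflavanone 11, where the route is rejoined (ketone reduction under dynamic kinetic resolution to 12, acid to 14).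

**Further compounds**
F1 | step 2 | 3-chloro-3-methylbut-1-yne (bought) | CC(C)(Cl)C#C
F2 | step 2 | 4-acetyl-3-hydroxy-5-[(2-methylbut-3-yn-2-yl)oxy]phenyl pivalate | CC(=O)c1c(O)cc(OC(=O)C(C)(C)C)cc1OC(C)(C)C#C
F3 | step 2 | 8-acetyl-7-hydroxy-2,2-dimethyl-2H-chromen-5-yl pivalate | CC(=O)c1c(O)cc(OC(=O)C(C)(C)C)c2C=CC(C)(C)Oc12
F4 | step 4 | [2-(benzyloxy)-4-methoxyphenyl]boronic acid (bought) | COc1ccc(B(O)O)c(OCc2ccccc2)c1
F5 | step 4 | 9-[2-(benzyloxy)-4-methoxyphenyl]-2,2-dimethyl-10-oxo-3,4-dihydro-2H,10H-pyrano[2,3-f]chromen-5-yl pivalate | O=C1C(c4ccc(OC)cc4OCc5ccccc5)=COc2cc(OC(=O)C(C)(C)C)c3CCC(C)(C)Oc3c12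
F6 | step 4 | 9-[2-(benzyloxy)-4-methoxyphenyl]-5-hydroxy-2,2-dimethyl-3,4-dihydro-2H,10H-pyrano[2,3-f]chromen-10-one | O=C1C(c4ccc(OC)cc4OCc5ccccc5)=COc2cc(O)c3CCC(C)(C)Oc3c12
F0 | step 5 | none | none
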